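The earlier runs and the new flask were generated by integration on assumed constants; the scatter is artificial.

I have no constants for this flask, so I read one from the ash run. E, with the salt J from the second phase, turns Q into D. South-east and east differ from ash in their charge of Q and their time.

| flask | Q | J | E | remark | time | volume of the second phase over the first |
|---|---|---|---|---|---|---|
| ash | 14 mM | 30 mM | 2 mM | run made earlier |  |  |
| south-east | 12 mM | 30.0 mM | 2.0 mM |  | 6.0 min | 1.0 |
| east | 20 mM | 30.0 mM | 2.0 mM |  | 25 min | 1.0 |

- charges count per volume of the first phase; a concentration in a rate is the amount of a species over the volume of its own phase; every rate counts per litre of the first phase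
- the earlier runs hold the two phases in the same ratio of volumes as the flask asked about

- which of the two ends with the higher amount of D, in percent of the Q charged ("neither" if they lie within 2 percentage points) (south-east / east / neither)
- D at the end, in percent of the Q charged, south-east
- D at the end, in percent of the Q charged, east

- ash (time / min: D / %, Q / %): 1.33: 0, 99; 3.00: 5, 95; 8.00: 9, 86; 20.0: 24, 67

(scatter of a reading: 1.5 percentage points)

I read this table row by row, as fractions of the Q charged. The first row shows a loss of 1 percentage point, less than the scatter of 1.5 points, so I set it aside. The next two rows give loss constants of 0.0171 min⁻¹ and 0.0189 min⁻¹. The last row, with more Q lost than either, gives 0.0200 min⁻¹. This is my loss constant k, the fraction of the Q still present that goes each minute; the usual term is a pseudo-first-order constant. It is a reading from one charge of Q, and I assume it for the other two.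

The D column comes next. In the last row D is 72.7 % of the Q lost, and 9 points of the charge is in neither column. So I take the end state as that share of the charge standing as D, approached at the pace of k. My reckoning gives 8.23 % for south-east and 28.6 % for east.

The forecast names east, with 7.5 % for south-east and 26 % for east: “East clearly ends higher either way.” My figures stand above the forecast's on both flasks, but the order is the same.

The higher one is east: south-east gives 9.32 % and east 23.8 %, a gap of 14 points against the margin of 2 points.

    E + J ⇌ X + Z (K = 0.271, k = 29.1 M⁻¹ min⁻¹)
    Q + X → D + E (k = 23.4 M⁻¹ min⁻¹)
    2 X ⇌ G, settled at all times (K = 280 M⁻¹)
    D ⇌ L (K = 0.600, k = 0.0791 min⁻¹)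

Without the scatter, the ash run at its last reading has D at 22.5 %. Moving just the charge of Q to that of south-east gives 23.1 %, while moving just the time to that of south-east gives 9.14 %. I put k to use again on east. At 25 min it leaves 60.7 % of the Q, and east holds 65 %. With east read at 40 min, k leaves 44.9 %, and the flask holds 53 %.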